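**Strategy.** Everything rests on cutting the anomeric carbon out of a six-membered lactol: the dihydrofuran ring (O1, C2, C3, C3a, C7a) of the target is formed by contraction of a 3,4-diarylchroman-2-ol. The step exploits the O1–C2 bond, a 4-oxybenzylic aryl ether next to the C3 stereocentre: Baeyer–Villiger oxidation turns the masked aldehyde into a benzylic formate, which ionises and is recaptured by the phenol oxygen, trans to the C3 aryl group. All lactol isomers at the carbons that become C2 and the lost carbon converge; only the future C3, set by an isothiourea-catalysed o-quinone methide annulation, must be defined. Bromine-to-formyl exchange and debenzylation finish the synthesis.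

Key step: step 7

Assumption: the absolute sense of the isothiourea step is assigned by analogy with related Michael addition–lactonisations; (2S,3R)-HyperBTM is written for the (4S) lactone, and the mirror-image catalyst would be used if the opposite sense were found.

Step 1
Reactants: 1 4-bromo-2,6-difluorobenzaldehyde
Product: 2 2,6-bis(benzyloxy)-4-bromobenzaldehyde
Conditions: BnOH (2.3 equiv), NaH, DMF, 0 °C to 50 °C
Reagents that add atoms: benzyl alcohol, OCc1ccccc1
Why: Both fluorides sit ortho to the formyl group and should be displaced by benzyloxide in a double nucleophilic aromatic substitution (SNAr), fluoride being a far better leaving group than the para bromide.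

Step 2
Reactants: 2 2,6-bis(benzyloxy)-4-bromobenzaldehyde
Product: 3 2-(benzyloxy)-4-bromo-6-hydroxybenzaldehyde
Conditions: MgBr2·OEt2 (1.1 equiv), toluene–Et2O, reflux; then 1 M HCl
Reagents that add atoms: none
Why: Magnesium chelated between the aldehyde oxygen and one ortho ether oxygen activates that benzyl group for cleavage by bromide (chelation-controlled ortho-debenzylation), and the resulting magnesium phenoxide chelate should protect the second ether.

Step 3
Reactants: 3 2-(benzyloxy)-4-bromo-6-hydroxybenzaldehyde; 4 1,3-bis(benzyloxy)-5-bromobenzene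
Product: 6 (RS)-[2-(benzyloxy)-4-bromo-6-hydroxyphenyl][3,5-bis(benzyloxy)phenyl]methanol, via aryl Grignard reagent 5 (not isolated)
Conditions: 4, Mg, THF, rt (2.3 equiv of 5); then 3, THF, −20 to 0 °C; aq. NH4Cl
Reagents that add atoms: none
Why: Grignard addition to the aldehyde after the first equivalent has deprotonated the phenol; the carbinol centre forms racemic, which is immaterial because it is erased in the quinone methide of step 5.

Step 4
Reactants: 6 (RS)-[2-(benzyloxy)-4-bromo-6-hydroxyphenyl][3,5-bis(benzyloxy)phenyl]methanol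
Product: 7 3-(benzyloxy)-5-bromo-2-{(RS)-[3,5-bis(benzyloxy)phenyl](4-methylbenzenesulfonyl)methyl}phenol
Conditions: p-TolSO2H (1.5 equiv), CH2Cl2, rt
Reagents that add atoms: 4-methylbenzenesulfinic acid, Cc1ccc(cc1)S(=O)O
Why: The doubly ortho-oxygenated benzhydrol ionises under mild acid and the sulfinate is S-alkylated (SN1 substitution), which should give a bench-stable racemic o-quinone methide precursor.

Step 5
Reactants: 7 3-(benzyloxy)-5-bromo-2-{(RS)-[3,5-bis(benzyloxy)phenyl](4-methylbenzenesulfonyl)methyl}phenol; 8 [4-(benzyloxy)phenyl]acetic acid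
Product: 11 (3R,4S)-5-(benzyloxy)-3-[4-(benzyloxy)phenyl]-4-[3,5-bis(benzyloxy)phenyl]-7-bromo-3,4-dihydro-2H-chromen-2-one, via pivalic mixed anhydride 9 (not isolated), via o-quinone methide 10 (not isolated)
Conditions: 8, t-BuCOCl, i-Pr2NEt, CH2Cl2, 0 °C; then 7, (2S,3R)-HyperBTM (10 mol %), Cs2CO3, CH2Cl2, 0 °C to rt
Reagents that add atoms: none
Why: Isothiourea-catalysed Michael addition–lactonisation (formal [4+2] annulation) of the C1-ammonium enolate from 9 with quinone methide 10 released from 7 by base; the catalyst fixes the enolate face (acyl ammonium with 1,5-O···S contact, approach anti to its phenyl group) and the cis-selective approach of the quinone methide relays this to C4 (4S), while C3, although also set, is not needed later.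

Step 6
Reactants: 11 (3R,4S)-5-(benzyloxy)-3-[4-(benzyloxy)phenyl]-4-[3,5-bis(benzyloxy)phenyl]-7-bromo-3,4-dihydro-2H-chromen-2-one
Product: 12 (3R,4S)-5-(benzyloxy)-3-[4-(benzyloxy)phenyl]-4-[3,5-bis(benzyloxy)phenyl]-7-bromochroman-2-ol (anomer mixture at C2)
Conditions: DIBAL-H (1.1 equiv), CH2Cl2, −78 °C; Rochelle salt
Reagents that add atoms: none
Why: Partial reduction of the aryl lactone to the lactol (DIBAL-H reduction), the tetrahedral aluminate being stable at −78 °C; C3 and C4 are untouched and C2 forms as an anomer mixture that does not matter.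

Step 7
Reactants: 12 (3R,4S)-5-(benzyloxy)-3-[4-(benzyloxy)phenyl]-4-[3,5-bis(benzyloxy)phenyl]-7-bromochroman-2-ol
Product: 14 (2S,3S)-4-(benzyloxy)-2-[4-(benzyloxy)phenyl]-3-[3,5-bis(benzyloxy)phenyl]-6-bromo-2,3-dihydro-1-benzofuran, via benzylic formate 13 (not isolated)
Conditions: mCPBA (1.2 equiv), Na2HPO4, CH2Cl2, 0 °C to rt; then TFA (5 equiv), 0 °C
Reagents that add atoms: none
Why: Lactol 12 reacts as its hydroxy aldehyde tautomer: mCPBA adds to the anomeric carbon (chromanol C2) and, in the Criegee adduct, the secondary benzylic carbon (chromanol C3) migrates to oxygen with retention to give formate 13, which cuts C2 out of the ring skeleton. TFA then ionises the 4-benzyloxybenzylic C–O bond and the phenol oxygen (old O1) captures the cation, so that the six-membered lactol ring ends as the five-membered O1–C2–C3–C3a–C7a ring with loss of formic acid. The closest known reaction types are the Baeyer–Villiger degradation of lactols and α-aryl aldehydes to nor-formates and the acid-mediated cyclodehydration of 1,2-diaryl-2-(2-hydroxyaryl)ethanols to trans-2,3-diaryl-2,3-dihydrobenzofurans. The ring closes in a 5-exo-trig mode, oxygen attacking the exocyclic terminus of the quinone-methide-like benzylic cation. The new C2 centre is controlled by the existing diaryl centre (chromanol C4, future C3): the 4-benzyloxyphenyl group settles anti to the C3 aryl group and reversible C2–O ionisation lets any cis ether equilibrate, so all C2/C3 isomers of 12 should converge on (2S,3S)-14. The step needs carbon rather than hydride migration, secured by the electron-rich benzylic migrating group, and cation capture faster than proton loss or hydride shift at the diaryl carbon, secured by the ortho phenol placed for five-membered ring closure and by the low temperature.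

Step 8
Reactants: 14 (2S,3S)-4-(benzyloxy)-2-[4-(benzyloxy)phenyl]-3-[3,5-bis(benzyloxy)phenyl]-6-bromo-2,3-dihydro-1-benzofuran
Product: 16 (2S,3S)-4-(benzyloxy)-2-[4-(benzyloxy)phenyl]-3-[3,5-bis(benzyloxy)phenyl]-2,3-dihydro-1-benzofuran-6-carbaldehyde, via aryllithium 15 (not isolated)
Conditions: n-BuLi (1.1 equiv), THF, −78 °C; then DMF; aq. NH4Cl
Reagents that add atoms: N,N-dimethylformamide, CN(C)C=O
Why: Bromine–lithium exchange is much faster than any deprotonation at −78 °C and the aryllithium is formylated by DMF (Bouveault formylation); the stereocentres are not involved.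

Step 9
Reactants: 16 (2S,3S)-4-(benzyloxy)-2-[4-(benzyloxy)phenyl]-3-[3,5-bis(benzyloxy)phenyl]-2,3-dihydro-1-benzofuran-6-carbaldehyde
Product: 17 (2S,3S)-3-(3,5-dihydroxyphenyl)-4-hydroxy-2-(4-hydroxyphenyl)-2,3-dihydro-1-benzofuran-6-carbaldehyde
Conditions: BCl3 (8 equiv), C6HMe5 (12 equiv), CH2Cl2, −78 °C; MeOH quench
Reagents that add atoms: none
Why: BCl3 cleaves the four aryl benzyl ethers at −78 °C while pentamethylbenzene scavenges the benzyl cations (Lewis acid debenzylation with a cation scavenger), conditions that should leave the aldehyde alone; if the C2–O bond ionised reversibly, reclosure would return the trans ring and C3 is not affected.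

**Compound list**

1 | 4-bromo-2,6-difluorobenzaldehyde | O=Cc1c(F)cc(Br)cc1F | starting material
2 | 2,6-bis(benzyloxy)-4-bromobenzaldehyde | O=Cc1c(OCc2ccccc2)cc(Br)cc1OCc1ccccc1 | intermediate
3 | 2-(benzyloxy)-4-bromo-6-hydroxybenzaldehyde | O=Cc1c(O)cc(Br)cc1OCc1ccccc1 | intermediate
4 | 1,3-bis(benzyloxy)-5-bromobenzene | Brc1cc(OCc2ccccc2)cc(OCc2ccccc2)c1 | starting material
5 | [3,5-bis(benzyloxy)phenyl]magnesium bromide (not isolated) | Br[Mg]c1cc(OCc2ccccc2)cc(OCc2ccccc2)c1 | intermediate
6 | (RS)-[2-(benzyloxy)-4-bromo-6-hydroxyphenyl][3,5-bis(benzyloxy)phenyl]methanol | OC(c1cc(OCc2ccccc2)cc(OCc2ccccc2)c1)c1c(O)cc(Br)cc1OCc1ccccc1 | intermediate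
7 | 3-(benzyloxy)-5-bromo-2-{(RS)-[3,5-bis(benzyloxy)phenyl](4-methylbenzenesulfonyl)methyl}phenol | Cc1ccc(cc1)S(=O)(=O)C(c1cc(OCc2ccccc2)cc(OCc2ccccc2)c1)c1c(O)cc(Br)cc1OCc1ccccc1 | intermediate
8 | [4-(benzyloxy)phenyl]acetic acid | OC(=O)Cc1ccc(OCc2ccccc2)cc1 | starting material
9 | [4-(benzyloxy)phenyl]acetic 2,2-dimethylpropanoic anhydride (not isolated) | CC(C)(C)C(=O)OC(=O)Cc1ccc(OCc2ccccc2)cc1 | intermediate
10 | 5-(benzyloxy)-3-bromo-6-{[3,5-bis(benzyloxy)phenyl]methylidene}cyclohexa-2,4-dien-1-one, o-quinone methide (not isolated) | O=C1C=C(Br)C=C(OCc2ccccc2)C1=Cc1cc(OCc2ccccc2)cc(OCc2ccccc2)c1 | intermediate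
11 | (3R,4S)-5-(benzyloxy)-3-[4-(benzyloxy)phenyl]-4-[3,5-bis(benzyloxy)phenyl]-7-bromo-3,4-dihydro-2H-chromen-2-one (cis; the 3S epimer from base epimerisation is carried along) | O=C1Oc2cc(Br)cc(OCc3ccccc3)c2[C@H](c2cc(OCc3ccccc3)cc(OCc3ccccc3)c2)[C@@H]1c1ccc(OCc2ccccc2)cc1 | intermediate
12 | (3R,4S)-5-(benzyloxy)-3-[4-(benzyloxy)phenyl]-4-[3,5-bis(benzyloxy)phenyl]-7-bromochroman-2-ol, anomer mixture at C2 | OC1Oc2cc(Br)cc(OCc3ccccc3)c2[C@H](c2cc(OCc3ccccc3)cc(OCc3ccccc3)c2)[C@@H]1c1ccc(OCc2ccccc2)cc1 | intermediate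
13 | (1R,2S)-2-[2-(benzyloxy)-4-bromo-6-hydroxyphenyl]-1-[4-(benzyloxy)phenyl]-2-[3,5-bis(benzyloxy)phenyl]ethyl formate (not isolated) | O=CO[C@@H](c1ccc(OCc2ccccc2)cc1)[C@@H](c1cc(OCc2ccccc2)cc(OCc2ccccc2)c1)c1c(O)cc(Br)cc1OCc1ccccc1 | intermediate
14 | (2S,3S)-4-(benzyloxy)-2-[4-(benzyloxy)phenyl]-3-[3,5-bis(benzyloxy)phenyl]-6-bromo-2,3-dihydro-1-benzofuran (trans) | Brc1cc(OCc2ccccc2)c2c(c1)O[C@H](c1ccc(OCc3ccccc3)cc1)[C@H]2c1cc(OCc2ccccc2)cc(OCc2ccccc2)c1 | intermediate
15 | {(2S,3S)-4-(benzyloxy)-2-[4-(benzyloxy)phenyl]-3-[3,5-bis(benzyloxy)phenyl]-2,3-dihydro-1-benzofuran-6-yl}lithium (not isolated) | [Li]c1cc(OCc2ccccc2)c2c(c1)O[C@H](c1ccc(OCc3ccccc3)cc1)[C@H]2c1cc(OCc2ccccc2)cc(OCc2ccccc2)c1 | intermediate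
16 | (2S,3S)-4-(benzyloxy)-2-[4-(benzyloxy)phenyl]-3-[3,5-bis(benzyloxy)phenyl]-2,3-dihydro-1-benzofuran-6-carbaldehyde | O=Cc1cc(OCc2ccccc2)c2c(c1)O[C@H](c1ccc(OCc3ccccc3)cc1)[C@H]2c1cc(OCc2ccccc2)cc(OCc2ccccc2)c1 | intermediate
17 | (2S,3S)-3-(3,5-dihydroxyphenyl)-4-hydroxy-2-(4-hydroxyphenyl)-2,3-dihydro-1-benzofuran-6-carbaldehyde | O=Cc1cc(O)c2c(c1)O[C@H](c1ccc(O)cc1)[C@H]2c1cc(O)cc(O)c1 | target

**Step count.** Total: 9 steps. Longest linear sequence: 9 steps (1 to 17); 4 and 8 enter as purchased.

**Steps most likely to fail**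

Step 7 (key step). Hydride instead of carbon migration in the Criegee adduct would return lactone 11. A long-lived benzylic cation could also lose the neighbouring proton or take a 1,2-hydride shift, which would erode the configuration of the diaryl carbon. The fallback sets out from lactol 12 and replaces the peracid by a radical fragmentation. Hypoiodite formation (PhI(OAc)2, I2, hν, CH2Cl2) gives the anomeric alkoxy radical, whose β-scission cleaves the C2–C3 bond. The benzylic radical is oxidised and trapped as acetate while the old C2 stays on the phenol oxygen as a formate, giving 2-{(1S)-2-(acetyloxy)-2-[4-(benzyloxy)phenyl]-1-[3,5-bis(benzyloxy)phenyl]ethyl}-3-(benzyloxy)-5-bromophenyl formate F1. K2CO3 in MeOH removes the aryl formate and the phenoxide displaces the benzylic acetate. A brief treatment with catalytic TsOH equilibrates any cis ether, and the route is rejoined at 14.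

Step 5. Facial selectivity may be poor on a quinone methide that carries a benzyloxy group next to the methide carbon. Because C4 is set relative to the catalyst-controlled C3, a low diastereomer ratio would appear as low enantiomeric purity after step 7. The fallback sets out from aldehyde 3 and sets the diaryl centre directly. Wittig olefination with lactonisation (Ph3P=CHCO2Et, PhNEt2, reflux) gives 5-(benzyloxy)-7-bromo-2H-chromen-2-one F2. Rhodium-catalysed asymmetric conjugate addition of 3,5-bis(benzyloxy)phenylboronic acid (Rh(acac)(C2H4)2, Segphos enantiomer chosen for the 4S product, dioxane–H2O, 60 °C) gives (4S)-5-(benzyloxy)-4-[3,5-bis(benzyloxy)phenyl]-7-bromo-3,4-dihydro-2H-chromen-2-one F3. Arylation of its lithium enolate (LiHMDS, THF, −78 °C) with bis[4-(benzyloxy)phenyl]iodonium triflate rejoins the route at 11, as a C3 epimer mixture that step 7 tolerates.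

Step 9. Lewis acid opening of the benzylic C2–O bond, or C-benzylation of the electron-rich rings by escaping benzyl cations, may degrade the product during debenzylation. The fallback sets out from aldehyde 16 and avoids the Lewis acid. The formyl group is masked (HC(OMe)3, PPTS, MeOH) as (2S,3S)-4-(benzyloxy)-2-[4-(benzyloxy)phenyl]-3-[3,5-bis(benzyloxy)phenyl]-6-(dimethoxymethyl)-2,3-dihydro-1-benzofuran F4. Hydrogenolysis (H2, Pd/C, EtOAc–MeOH) removes the four benzyl groups to give (2S,3S)-3-(3,5-dihydroxyphenyl)-6-(dimethoxymethyl)-2-(4-hydroxyphenyl)-2,3-dihydro-1-benzofuran-4-ol F5. Dilute aqueous acid (AcOH–H2O–THF, rt) then releases the aldehyde and arrives at target 17.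

**Further compounds**

F1 | step 7 | 2-{(1S)-2-(acetyloxy)-2-[4-(benzyloxy)phenyl]-1-[3,5-bis(benzyloxy)phenyl]ethyl}-3-(benzyloxy)-5-bromophenyl formate (acetoxy carbon as epimer mixture) | CC(=O)OC(c1ccc(OCc2ccccc2)cc1)[C@@H](c1cc(OCc2ccccc2)cc(OCc2ccccc2)c1)c1c(OC=O)cc(Br)cc1OCc1ccccc1
F2 | step 5 | 5-(benzyloxy)-7-bromo-2H-chromen-2-one | O=C1C=Cc2c(OCc3ccccc3)cc(Br)cc2O1
F3 | step 5 | (4S)-5-(benzyloxy)-4-[3,5-bis(benzyloxy)phenyl]-7-bromo-3,4-dihydro-2H-chromen-2-one | O=C1C[C@@H](c2cc(OCc3ccccc3)cc(OCc3ccccc3)c2)c2c(OCc3ccccc3)cc(Br)cc2O1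
F4 | step 9 | (2S,3S)-4-(benzyloxy)-2-[4-(benzyloxy)phenyl]-3-[3,5-bis(benzyloxy)phenyl]-6-(dimethoxymethyl)-2,3-dihydro-1-benzofuran | COC(OC)c1cc(OCc2ccccc2)c2c(c1)O[C@H](c1ccc(OCc3ccccc3)cc1)[C@H]2c1cc(OCc2ccccc2)cc(OCc2ccccc2)c1
F5 | step 9 | (2S,3S)-3-(3,5-dihydroxyphenyl)-6-(dimethoxymethyl)-2-(4-hydroxyphenyl)-2,3-dihydro-1-benzofuran-4-ol | COC(OC)c1cc(O)c2c(c1)O[C@H](c1ccc(O)cc1)[C@H]2c1cc(O)cc(O)c1
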